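## Structural features

Lespedezaflavanone C (19) is a (2R,3R)-3-hydroxyflavanone. A phloroglucinol-type benzene ring (ring A) is fused through C4a–C8a to a dihydropyranone (ring C: O1, C2, C3, C4), and C2 carries a 4-hydroxyphenyl ring (ring B). The only stereocentres, C2 (aryl) and C3 (OH), are neighbours and trans; C3 is α to the C4 ketone and C2 is a benzylic ether carbon β to it. Two 3-methylbut-2-enyl (prenyl) groups sit on C8 of ring A and on C3' of ring B, each ortho to a free phenol (7-OH, 4'-OH), and the 5-OH is chelated to the ketone. The fragile elements are the trisubstituted alkenes (electrophilic oxidants; acid, which closes the neighbouring phenols onto them as chromans), the β-aryloxy ketone (loss of O1 from a C3 enolate), and C2, which can open through a quinone methide once O4' is an anion. The real difficulty is to place the ring A prenyl group at C8 and not at the electronically equivalent C6, and to carry the C2/C3 pair intact through ring formation and deprotection. The key step uses the fact that C8 is the direct neighbour of C8a: C4a and C8a are the α- and β-carbons of the enone of a finished ring C, and C5–C8 come from a 1,1,3-trioxygenated four-carbon diene whose nucleophilic terminus (future C8) already bears the prenyl group.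

## Logic of the disconnections

**19 from 18.** The C3–O–Si and C4'–O–Si bonds are cut last. Both protecting groups are silyl ethers, so one buffered fluoride treatment frees 19. An acetal on O4' was rejected because its removal needs acid next to two ortho-prenyl phenols. The forward step needs a fluoride source that is not basic enough to form the 4'-phenoxide and not acidic.

**18 from 12 and 16.** The C8–C8a and C4a–C5 bonds are cut, which removes ring A from the heterocycle. C8a is the β-carbon and C4a the α-carbon of the enone in 12. In 16 the nucleophilic terminus carries the prenyl group and the other terminus is at the carboxylic oxidation level. The 5,7-dioxygenation, the C8 prenyl group and the position of O1 therefore follow from one polarity-matched union. A pentasubstituted arene is exchanged for an acyclic triene and a monocyclic pyranone that already holds C2 and C3. The demand is that C4a of 12 carries bromine, which supplies the third unsaturation by loss of HBr and blocks enolisation at C4a. Addition puts H-8a and Br on the same face, so an anti E2 elimination is not possible. The loss of HBr has to run stepwise under weakly basic, non-nucleophilic conditions in which O1 is not expelled.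

**16 from 15, 14, and then 13 and 2.** Two O–Si bonds are cut in turn, then the C4–C5 bond of 14. The gain is a commercial β-keto ester and an allylic bromide. The demand is alkylation at the γ-carbon only, which the dianion provides.

**12 from 11.** No skeletal bond is cut; only the configuration at C3 changes. The cycloaddition that builds the ring is endo-selective and gives the cis isomer, while the trans arrangement is the thermodynamic one. The demand is enolisation at C3 without opening the ring at O1–C2.

**11 from 4 and 8 (through 9 and 10).** The C2–C3 and O1–C6 bonds of the pyranone are cut (hetero-Diels–Alder), and then C5–Br. One catalytic step joins an achiral aldehyde and an achiral diene and sets C2. Bromine is introduced on the silyl enol ether of the primary adduct and not on the finished enone, because only there is C5 far more nucleophilic than the prenyl alkene. The demand is a chiral Lewis acid that controls the aldehyde face with an electron-rich aromatic aldehyde.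

**8 from 7, 6 and 5.** Two O–Si bonds and the C1–O bond are cut. The C3 oxygen of the target is traced to an α'-oxidation of a commercial vinylogous ester. The demand is oxidation under neutral conditions.

**4 from 3, and 3 from 1 and 2.** The O–Si bond and the aryl C3–CH2 bond are cut. The ring B prenyl group is attached to a commercial phenol aldehyde in one step by ortho C-alkylation, at the cost of a moderate yield.

## Other disconnections considered

**Alternative 1:** The C3'–CH2 and C8–CH2 bonds are cut, so both prenyl groups become O-allyl ethers of a finished flavanonol.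
- Forward step: bis-ether A1 is warmed with Eu(fod)3. The 4'-O-(1,1-dimethylallyl) group undergoes an aromatic Claisen shift to C3'. The 5-O-prenyl group undergoes a Claisen shift to C6 and then a Cope shift to C8. This gives A2 without closing a ring.
- In its favour: both sigmatropic processes are known reaction types on flavonoid ethers. No carbanion or oxidant meets the prenyl groups. The core can be made by ordinary flavonoid chemistry before any alkene is present.
- Against it here: A1 requires three phenols and one secondary alcohol to be told apart, with the prenyl ether on the chelated, least reactive 5-OH. The C6 dienone can tautomerise before the Cope shift and leave a 6-(1,1-dimethylallyl) isomer, so the 6/8 outcome depends on rates. A Lewis acid at elevated temperature is applied to an epimerisable β-hydroxy ketone and to ortho-prenyl phenols that can close to chromans.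
- Comparison: structurally the alternative decorates bought arenes, whereas the chosen plan builds ring A. Mechanistically the alternative is the better one, since it uses precedented pericyclic chemistry and the chosen key step is unprecedented. On regiocontrol the chosen plan is better, because the prenyl position follows from which diene terminus attacks C8a. In step economy the two are about equal once the asymmetric synthesis and selective protection of the core are counted.

**Alternative 2:** The C3–C4 bond is cut. Ring C opens to dialdehyde A3, in which an α-aryl-α-aryloxy acetaldehyde hangs on O1 next to the ring A formyl group.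
- Forward step: an aminoindanol-derived triazolium salt with a weak amine base turns the ring A aldehyde into an acyl anion equivalent. This adds to the aliphatic aldehyde (6-exo-trig) and gives A4. C3 is set directly and C2 by selection between the rapidly racemising enantiomers of A3.
- In its favour: one catalytic step creates ring C and both stereocentres from a racemate, and no separate epimerisation is needed. In the number of operations that handle stereochemistry it is better than the chosen plan.
- Against it here: the ring A aldehyde is electron-rich and flanked by two ortho oxygens, so the carbene should add faster to the aliphatic aldehyde and give the regioisomeric acyloin. The benzoin step is reversible and the β-aryloxy α-hydroxy ketone can epimerise under the same base. The ring A building block needs the prenyl group next to the alkylated oxygen, which brings back the choice between two ortho oxygens. Three acetals must be removed with acid at the end.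
- Comparison: structurally both plans join two fragments of similar size late. Mechanistically the risk is comparable (equal): a known reaction class in an untested chemoselectivity setting against an unprecedented cycloaromatisation. The prenyl regiochemistry is secured better in the chosen plan. The step count is equal or slightly lower for the alternative.

**Alternative 3:** The C4–C4a bond is cut. Ring C opens to aryl bromide A5, whose chain ends in an N-methoxy-N-methylamide.
- Forward step: n-BuLi exchanges the C4a bromine at low temperature and the aryllithium attacks the amide carbonyl (6-exo-trig). The chelated tetrahedral intermediate collapses on work-up to ketone A6.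
- In its favour: bromine–lithium exchange followed by intramolecular acylation is a reliable chromanone closure, and the stereocentres are made beforehand in an open chain. The ring-forming step is better founded than the chosen key step.
- Against it here: the O1–C2 ether must be made by substitution at a benzylic carbon bearing a p-alkoxyaryl group, with a phenol blocked on both ortho positions, which invites ionisation and loss of configuration at C2. The acidic C3–H and the β-aryloxy group set up E1cB loss of the phenoxide if the aryllithium acts as a base. The pentasubstituted ring A must be made regioselectively from a symmetric phloroglucinol, so the 6/8 issue moves to the arene synthesis. Three acetals again need acid at the end.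
- Comparison: structurally both plans keep ring B and the stereocentres as spectators in the key step. Mechanistically the alternative is better. Safety of C2 is equal or slightly worse for the alternative. In step economy the chosen plan is better by roughly four to six steps.

Key step: step 11

Remark on the chemistry: the (1S,2R)-aminoindanol-derived ligand of CrCl(L) is assumed to direct the diene to the aldehyde face that gives (2R), by analogy with the facial preference of this catalyst class; if a model cycloaddition shows the opposite sense, the mirror-image ligand is used.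

## Route

Step 1
Reactants: 1 4-hydroxybenzaldehyde; 2 prenyl bromide (1-bromo-3-methylbut-2-ene)
Product: 3 4-hydroxy-3-(3-methylbut-2-en-1-yl)benzaldehyde
Conditions: aq. KOH (10%), rt
Reagents that add atoms: none
Why: Ortho C-alkylation of a phenoxide (SN2 at the allylic bromide): in water the phenoxide oxygen is strongly solvated, so the ring carbon ortho to it attacks, the para position being blocked by the formyl group; the O-prenyl ether and diprenylated phenol are expected by-products and are removed by chromatography.

Step 2
Reactants: 3 4-hydroxy-3-(3-methylbut-2-en-1-yl)benzaldehyde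
Product: 4 3-(3-methylbut-2-en-1-yl)-4-(triisopropylsilyloxy)benzaldehyde
Conditions: i-Pr3SiCl, imidazole, DMF, rt
Reagents that add atoms: triisopropylsilyl chloride, CC(C)[Si](Cl)(C(C)C)C(C)C
Why: Silyl ether formation: the bulky silyl group survives Lewis acids, amine bases and 80 °C and is removed together with the C3 silyl ether by fluoride, so no acid is needed at the end next to the ortho-prenyl phenols.

Step 3
Reactants: 5 (E)-4-methoxybut-3-en-2-one
Product: 6 (E)-3-(tert-butyldimethylsilyloxy)-1-methoxybuta-1,3-diene
Conditions: t-BuMe2SiOTf, Et3N, Et2O, 0 °C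
Reagents that add atoms: tert-butyldimethylsilyl trifluoromethanesulfonate, CC(C)(C)[Si](C)(C)OS(=O)(=O)C(F)(F)F
Why: Soft enolisation and O-silylation (silyl enol ether formation): the methyl group is the only enolisable position of the vinylogous ester, so the 2-silyloxy diene forms without regiochemical choice.

Step 4
Reactants: 6 (E)-3-(tert-butyldimethylsilyloxy)-1-methoxybuta-1,3-diene
Product: 7 (E)-1-(tert-butyldimethylsilyloxy)-4-methoxybut-3-en-2-one
Conditions: DMDO, acetone/CH2Cl2, −78 → 0 °C
Reagents that add atoms: dimethyldioxirane, CC1(C)OO1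
Why: Rubottom oxidation: the neutral dioxirane attacks the terminal, most electron-rich silyl enol ether double bond, and ring opening with 1,4 O-to-O silyl migration gives the α-silyloxy ketone, so the future C3 oxygen arrives already protected and the acid-labile β-methoxy enone never meets acid.

Step 5
Reactants: 7 (E)-1-(tert-butyldimethylsilyloxy)-4-methoxybut-3-en-2-one
Product: 8 (1E,3Z)-4-(tert-butyldimethylsilyloxy)-1-methoxy-3-(triethylsilyloxy)buta-1,3-diene
Conditions: Et3SiOTf, Et3N, Et2O, −78 → 0 °C
Reagents that add atoms: triethylsilyl trifluoromethanesulfonate, CC[Si](CC)(CC)OS(=O)(=O)C(F)(F)F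
Why: Soft enolisation and O-silylation at the only α-CH2 give the 1,3,4-trioxygenated diene; the Z enol ether is expected, and its geometry is not critical because C3 of the pyranone is equilibrated in step 7.

Step 6
Reactants: 4 3-(3-methylbut-2-en-1-yl)-4-(triisopropylsilyloxy)benzaldehyde; 8 (1E,3Z)-4-(tert-butyldimethylsilyloxy)-1-methoxy-3-(triethylsilyloxy)buta-1,3-diene
Product: 11 (2R,3S)-5-bromo-3-(tert-butyldimethylsilyloxy)-2-[3-(3-methylbut-2-en-1-yl)-4-(triisopropylsilyloxy)phenyl]-2,3-dihydro-4H-pyran-4-one, via cycloadduct silyl enol ether 9 (not isolated), via bromo methoxy ketone 10 (not isolated)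
Conditions: CrCl(L) (5 mol %; L = O,N,O-Schiff base dianion from (1S,2R)-1-amino-2-indanol and 3-(1-adamantyl)-2-hydroxy-5-methylbenzaldehyde), 4 Å MS, t-BuOMe, rt; NBS, THF, −78 °C; Et3N, −78 → 0 °C
Reagents that add atoms: N-bromosuccinimide, O=C1CCC(=O)N1Br
Why: Catalytic asymmetric hetero-Diels–Alder reaction: the chiral Lewis acid of trivalent chromium binds the aldehyde and exposes one carbonyl face to the nucleophilic C4 of 8, which sets C2 (R), while the endo transition state places the aryl group cis to the C3 silyloxy group in 9. NBS then brominates the silyl enol ether carbon C5 (α-halogenation of a silyl enol ether, far faster than attack on the prenyl alkene), and Et3N removes the acidified C5–H of 10 so that methanol leaves from the acetal carbon (E1cB) to give the bromo-enone.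

Step 7
Reactants: 11 (2R,3S)-5-bromo-3-(tert-butyldimethylsilyloxy)-2-[3-(3-methylbut-2-en-1-yl)-4-(triisopropylsilyloxy)phenyl]-2,3-dihydro-4H-pyran-4-one
Product: 12 (2R,3R)-5-bromo-3-(tert-butyldimethylsilyloxy)-2-[3-(3-methylbut-2-en-1-yl)-4-(triisopropylsilyloxy)phenyl]-2,3-dihydro-4H-pyran-4-one
Conditions: DBU (0.2 equiv), CH2Cl2, 0 °C → rt
Reagents that add atoms: none
Why: Base-catalysed epimerisation at C3 through the enol(ate) of the ketone (thermodynamic equilibration): the trans isomer, with aryl and silyloxy groups both pseudo-equatorial, should dominate, C2 is not deprotonated and keeps its configuration, and recovered cis isomer is resubmitted.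

Step 8
Reactants: 13 methyl acetoacetate; 2 prenyl bromide (1-bromo-3-methylbut-2-ene)
Product: 14 methyl 7-methyl-3-oxooct-6-enoate
Conditions: NaH, THF, 0 °C; n-BuLi, 0 °C; 2, 0 °C → rt; aq. HCl
Reagents that add atoms: none
Why: γ-Alkylation of a β-keto ester dianion: NaH removes the C2 proton and n-BuLi the C4 proton, and the more basic terminal carbanion displaces the allylic bromide (SN2), so the prenyl group is attached only at C4.

Step 9
Reactants: 14 methyl 7-methyl-3-oxooct-6-enoate
Product: 15 methyl 7-methyl-3-(trimethylsilyloxy)octa-2,6-dienoate (mixture of geometric isomers)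
Conditions: Me3SiCl, Et3N, toluene, rt
Reagents that add atoms: chlorotrimethylsilane, C[Si](C)(C)Cl
Why: O-Silylation of the enolised β-keto ester (silyl enol ether formation) under amine base; only the enol oxygen reacts and the prenyl alkene is inert.

Step 10
Reactants: 15 methyl 7-methyl-3-(trimethylsilyloxy)octa-2,6-dienoate
Product: 16 1-methoxy-7-methyl-1,3-bis(trimethylsilyloxy)octa-1,3,6-triene (mixture of geometric isomers)
Conditions: LiN(i-Pr)2, THF, −78 °C; Me3SiCl, −78 → 20 °C
Reagents that add atoms: chlorotrimethylsilane, C[Si](C)(C)Cl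
Why: Kinetic γ-deprotonation with LiN(i-Pr)2 and O-silylation of the dienolate give the 1-methoxy-1,3-bis(silyloxy)diene; the geometry of both enol ethers is erased in step 11, and the triene is used directly after removal of LiCl.

Step 11
Reactants: 12 (2R,3R)-5-bromo-3-(tert-butyldimethylsilyloxy)-2-[3-(3-methylbut-2-en-1-yl)-4-(triisopropylsilyloxy)phenyl]-2,3-dihydro-4H-pyran-4-one; 16 1-methoxy-7-methyl-1,3-bis(trimethylsilyloxy)octa-1,3,6-triene
Product: 18 (2R,3R)-3-(tert-butyldimethylsilyloxy)-5,7-dihydroxy-8-(3-methylbut-2-en-1-yl)-2-[3-(3-methylbut-2-en-1-yl)-4-(triisopropylsilyloxy)phenyl]chroman-4-one, via cis-fused bromo cycloadduct 17 (not isolated)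
Conditions: 16 (3 equiv), 2,6-lutidine, toluene, 80 °C; (CF3)2CHOH, 40 °C; aq. NH4Cl
Reagents that add atoms: none
Why: Proposed new method: the bromo-enone of 12 serves as an ynone equivalent towards the electron-rich triene 16; the closest known reaction type is the cycloaromatisation of 1-alkoxy-1,3-bis(silyloxy)dienes with halo-quinones and with chromones carrying an acceptor at C3, which has not been run on a monocyclic 5-halo-2,3-dihydropyran-4-one. The prenyl-bearing C4 terminus of 16, which has the largest HOMO coefficient, bonds to C6 of the pyranone (the enone β-carbon, future C8a) and the ketene acetal carbon bonds to C5 (future C4a), either in one asynchronous [4+2] event or as a Mukaiyama–Michael addition followed by acylation of the bromo-enolate; in both readings ring A closes as a six-membered carbocycle ([4+2] closure, or 6-(enolexo)-exo-trig attack on the ester carbonyl), giving the cis-fused adduct 17. Hexafluoroisopropanol then cleaves the ketene O,O-acetal and the silyl enol ether, so C5 and C7 become a 1,3-diketone that enolises through C6. In this enol the tertiary C4a–Br bond is allylic; because H-8a and Br are cis in 17 an anti-periplanar E2 path is not available, and loss of HBr is expected to run stepwise, by enol-assisted ionisation of bromide and loss of H-8a to the lutidine, driven by formation of the phloroglucinol ring. No stereocentre is created: the four new sp3 centres of 17 are destroyed on aromatisation, and C2 and C3 are not involved, C3 already having the favoured trans arrangement. The selectivity the step needs is regiochemical, prenyl at C8 and not at C6, and it is fixed by the matched polarity of the nucleophilic diene terminus and the β-carbon of the vinylogous ester. The second demand is that O1 stays on C8a: bromine blocks enolisation at C4a, and the weakly basic, buffered medium keeps the diketone as its C6-centred enol, so no C8 enolate is available to expel O1.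

Step 12
Reactants: 18 (2R,3R)-3-(tert-butyldimethylsilyloxy)-5,7-dihydroxy-8-(3-methylbut-2-en-1-yl)-2-[3-(3-methylbut-2-en-1-yl)-4-(triisopropylsilyloxy)phenyl]chroman-4-one
Product: 19 lespedezaflavanone C [(2R,3R)-3,5,7-trihydroxy-2-[4-hydroxy-3-(3-methylbut-2-en-1-yl)phenyl]-8-(3-methylbut-2-en-1-yl)chroman-4-one]
Conditions: Bu4NF, AcOH (1:1), THF, 0 °C → rt
Reagents that add atoms: none
Why: Fluoride-induced cleavage of both Si–O bonds (desilylation); acetic acid buffers the medium so that neither the 4'-phenoxide, which could open ring C through a quinone methide, nor a C3 enolate is formed, no strong acid is present to close the prenyl groups onto the phenols, and C2 and C3 are not touched.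

## Compound list

1 | 4-hydroxybenzaldehyde | O=Cc1ccc(O)cc1 | starting material
2 | prenyl bromide (1-bromo-3-methylbut-2-ene) | CC(C)=CCBr | starting material
3 | 4-hydroxy-3-(3-methylbut-2-en-1-yl)benzaldehyde | CC(C)=CCc1cc(C=O)ccc1O | intermediate
4 | 3-(3-methylbut-2-en-1-yl)-4-(triisopropylsilyloxy)benzaldehyde | CC(C)=CCc1cc(C=O)ccc1O[Si](C(C)C)(C(C)C)C(C)C | intermediate
5 | (E)-4-methoxybut-3-en-2-one | CO/C=C/C(C)=O | starting material
6 | (E)-3-(tert-butyldimethylsilyloxy)-1-methoxybuta-1,3-diene | CO/C=C/C(=C)O[Si](C)(C)C(C)(C)C | intermediate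
7 | (E)-1-(tert-butyldimethylsilyloxy)-4-methoxybut-3-en-2-one | CO/C=C/C(=O)CO[Si](C)(C)C(C)(C)C | intermediate
8 | (1E,3Z)-4-(tert-butyldimethylsilyloxy)-1-methoxy-3-(triethylsilyloxy)buta-1,3-diene | CO/C=C/C(O[Si](CC)(CC)CC)=C/O[Si](C)(C)C(C)(C)C | intermediate
9 | (2R,3S)-3-(tert-butyldimethylsilyloxy)-6-methoxy-2-[3-(3-methylbut-2-en-1-yl)-4-(triisopropylsilyloxy)phenyl]-4-(triethylsilyloxy)-3,6-dihydro-2H-pyran (C6 not assigned) | CC(C)=CCc1cc(ccc1O[Si](C(C)C)(C(C)C)C(C)C)[C@H]1OC(OC)C=C(O[Si](CC)(CC)CC)[C@H]1O[Si](C)(C)C(C)(C)C | intermediate (not isolated)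
10 | (2R,3S)-5-bromo-3-(tert-butyldimethylsilyloxy)-6-methoxy-2-[3-(3-methylbut-2-en-1-yl)-4-(triisopropylsilyloxy)phenyl]tetrahydro-4H-pyran-4-one (C5, C6 not assigned) | CC(C)=CCc1cc(ccc1O[Si](C(C)C)(C(C)C)C(C)C)[C@H]1OC(OC)C(Br)C(=O)[C@H]1O[Si](C)(C)C(C)(C)C | intermediate (not isolated)
11 | (2R,3S)-5-bromo-3-(tert-butyldimethylsilyloxy)-2-[3-(3-methylbut-2-en-1-yl)-4-(triisopropylsilyloxy)phenyl]-2,3-dihydro-4H-pyran-4-one (cis) | CC(C)=CCc1cc(ccc1O[Si](C(C)C)(C(C)C)C(C)C)[C@H]1OC=C(Br)C(=O)[C@H]1O[Si](C)(C)C(C)(C)C | intermediate
12 | (2R,3R)-5-bromo-3-(tert-butyldimethylsilyloxy)-2-[3-(3-methylbut-2-en-1-yl)-4-(triisopropylsilyloxy)phenyl]-2,3-dihydro-4H-pyran-4-one (trans) | CC(C)=CCc1cc(ccc1O[Si](C(C)C)(C(C)C)C(C)C)[C@H]1OC=C(Br)C(=O)[C@@H]1O[Si](C)(C)C(C)(C)C | intermediate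
13 | methyl acetoacetate | COC(=O)CC(C)=O | starting material
14 | methyl 7-methyl-3-oxooct-6-enoate | COC(=O)CC(=O)CCC=C(C)C | intermediate
15 | methyl 7-methyl-3-(trimethylsilyloxy)octa-2,6-dienoate (geometric isomers) | COC(=O)C=C(CCC=C(C)C)O[Si](C)(C)C | intermediate
16 | 1-methoxy-7-methyl-1,3-bis(trimethylsilyloxy)octa-1,3,6-triene (geometric isomers) | COC(O[Si](C)(C)C)=CC(O[Si](C)(C)C)=CCC=C(C)C | intermediate
17 | (2R,3R)-4a-bromo-3-(tert-butyldimethylsilyloxy)-5-methoxy-8-(3-methylbut-2-en-1-yl)-2-[3-(3-methylbut-2-en-1-yl)-4-(triisopropylsilyloxy)phenyl]-5,7-bis(trimethylsilyloxy)-2,3,4a,5,8,8a-hexahydro-4H-chromen-4-one (cis ring fusion; C4a, C5, C8, C8a not assigned) | CC(C)=CCc1cc(ccc1O[Si](C(C)C)(C(C)C)C(C)C)[C@H]1OC2C(CC=C(C)C)C(O[Si](C)(C)C)=CC(OC)(O[Si](C)(C)C)C2(Br)C(=O)[C@@H]1O[Si](C)(C)C(C)(C)C | intermediate (not isolated)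
18 | (2R,3R)-3-(tert-butyldimethylsilyloxy)-5,7-dihydroxy-8-(3-methylbut-2-en-1-yl)-2-[3-(3-methylbut-2-en-1-yl)-4-(triisopropylsilyloxy)phenyl]chroman-4-one | CC(C)=CCc1cc(ccc1O[Si](C(C)C)(C(C)C)C(C)C)[C@H]1Oc2c(CC=C(C)C)c(O)cc(O)c2C(=O)[C@@H]1O[Si](C)(C)C(C)(C)C | intermediate
19 | lespedezaflavanone C, (2R,3R)-3,5,7-trihydroxy-2-[4-hydroxy-3-(3-methylbut-2-en-1-yl)phenyl]-8-(3-methylbut-2-en-1-yl)chroman-4-one | CC(C)=CCc1cc([C@H]2Oc3c(CC=C(C)C)c(O)cc(O)c3C(=O)[C@@H]2O)ccc1O | target

## Step count and least certain steps

Total step count: 12. Longest linear sequence: 7 steps (steps 3, 4, 5, 6, 7, 11, 12, starting from 5).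

**Step 11 (key step).** The vinylogous ester may be too weak a dienophile for a thermal addition. After addition, the cis-disposed H-8a/Br pair may fail to eliminate. Competing paths are halophilic debromination and expulsion of O1 from an enolate, both of which lead to ring-opened or resorcinol-type material, and acid-induced closure of a prenyl group onto the new 7-OH.

Fallback with known reactions only, setting out from 3 and returning at 19; ring A is bought and not built.
- MOMCl/i-Pr2NEt converts 3 into 4-(methoxymethoxy)-3-(3-methylbut-2-en-1-yl)benzaldehyde F1.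
- Commercial 2,4,6-trihydroxyacetophenone is C-prenylated with 2 (aq. KOH) to 1-[2,4,6-trihydroxy-3-(3-methylbut-2-en-1-yl)phenyl]ethanone F2.
- Two equivalents of MOMCl cap the para and the less hindered ortho oxygen, giving 1-[2-hydroxy-4,6-bis(methoxymethoxy)-3-(3-methylbut-2-en-1-yl)phenyl]ethanone F3. Its remaining chelated OH lies next to the prenyl group and so fixes the 8-prenyl pattern.
- Claisen–Schmidt condensation of F3 with F1 (KOH, EtOH) gives the (E)-2'-hydroxychalcone F4.
- t-BuMe2SiOTf/2,6-lutidine gives the 2'-O-silyl chalcone F5.
- Juliá–Colonna epoxidation (poly-L-leucine, urea–H2O2, DBU), a nucleophilic oxidation that leaves the prenyl groups alone, gives the (αR,βS)-epoxy ketone F6.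
- Buffered Bu4NF frees the 2'-phenol, which under mild acid opens the epoxide at the benzylic carbon with inversion (6-endo) to the trans tris-acetal flavanonol F7.
- Dilute methanolic HCl removes the three acetals and gives 19.

**Step 6.** Facial selectivity may be insufficient, because a 4-silyloxy substituent on the diene and an electron-rich aromatic aldehyde both lie outside the best-documented range of CrCl(L). Trapping of 9 by NBS may also be incomplete.

Fallback, setting out from 4 and returning at 12, so that step 7 is bypassed.
- 4 reacts with commercial (E)-1-methoxy-3-(trimethylsilyloxy)buta-1,3-diene under Ti(OiPr)4/BINOL catalysis (Mukaiyama aldol, then CF3CO2H; the BINOL enantiomer is chosen for the wanted C2 configuration). This gives (S)-2-[3-(3-methylbut-2-en-1-yl)-4-(triisopropylsilyloxy)phenyl]-2,3-dihydro-4H-pyran-4-one F8. The descriptor changes because C3 is unsubstituted; the arrangement at C2 is that of 12.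
- Kinetic enolisation at C3 (LiN(SiMe3)2, Me3SiCl, −78 °C) and Rubottom oxidation with DMDO anti to the aryl group give the trans hydroxy ketone F9.
- t-BuMe2SiOTf/2,6-lutidine gives the silyl ether F10.
- NBS, then Et3N, brominates C5 and gives 12.

**Step 7.** The C3 enolate may open the ring by loss of the vinylogous carboxylate O1. This consumes material and, if the ring recloses, scrambles C2.

Fallback, setting out from 11 and returning at 12; C3 is inverted by substitution and not by enolisation.
- HF·pyridine gives the cis alcohol F11.
- A Mitsunobu reaction (4-nitrobenzoic acid, PPh3, DIAD) inverts C3 by SN2 and gives the trans ester F12.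
- Et3N/MeOH methanolysis gives the trans alcohol F13.
- t-BuMe2SiOTf/2,6-lutidine gives 12.

**Step 4.** The methoxy enol ether double bond may be oxidised as well, or the acid-sensitive diene 6 may hydrolyse before it is oxidised.

Fallback, setting out from 5 and returning at 7, so that step 3 is not needed.
- α'-Acetoxylation of the enone with Mn(OAc)3 (benzene, reflux) gives (E)-4-methoxy-2-oxobut-3-en-1-yl acetate F14.
- K2CO3 (cat.)/MeOH gives (E)-1-hydroxy-4-methoxybut-3-en-2-one F15.
- t-BuMe2SiCl/imidazole gives 7.

## Further compounds

F1 | step 11 | 4-(methoxymethoxy)-3-(3-methylbut-2-en-1-yl)benzaldehyde | COCOc1ccc(C=O)cc1CC=C(C)C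
F2 | step 11 | 1-[2,4,6-trihydroxy-3-(3-methylbut-2-en-1-yl)phenyl]ethanone | CC(=O)c1c(O)cc(O)c(CC=C(C)C)c1O
F3 | step 11 | 1-[2-hydroxy-4,6-bis(methoxymethoxy)-3-(3-methylbut-2-en-1-yl)phenyl]ethanone | CC(=O)c1c(OCOC)cc(OCOC)c(CC=C(C)C)c1O
F4 | step 11 | (E)-1-[2-hydroxy-4,6-bis(methoxymethoxy)-3-(3-methylbut-2-en-1-yl)phenyl]-3-[4-(methoxymethoxy)-3-(3-methylbut-2-en-1-yl)phenyl]prop-2-en-1-one | COCOc1ccc(/C=C/C(=O)c2c(OCOC)cc(OCOC)c(CC=C(C)C)c2O)cc1CC=C(C)C
F5 | step 11 | (E)-1-[2-(tert-butyldimethylsilyloxy)-4,6-bis(methoxymethoxy)-3-(3-methylbut-2-en-1-yl)phenyl]-3-[4-(methoxymethoxy)-3-(3-methylbut-2-en-1-yl)phenyl]prop-2-en-1-one | COCOc1ccc(/C=C/C(=O)c2c(OCOC)cc(OCOC)c(CC=C(C)C)c2O[Si](C)(C)C(C)(C)C)cc1CC=C(C)C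
F6 | step 11 | [2-(tert-butyldimethylsilyloxy)-4,6-bis(methoxymethoxy)-3-(3-methylbut-2-en-1-yl)phenyl] {(2R,3S)-3-[4-(methoxymethoxy)-3-(3-methylbut-2-en-1-yl)phenyl]oxiran-2-yl} ketone | COCOc1ccc(cc1CC=C(C)C)[C@@H]1O[C@H]1C(=O)c1c(OCOC)cc(OCOC)c(CC=C(C)C)c1O[Si](C)(C)C(C)(C)C
F7 | step 11 | (2R,3R)-3-hydroxy-5,7-bis(methoxymethoxy)-2-[4-(methoxymethoxy)-3-(3-methylbut-2-en-1-yl)phenyl]-8-(3-methylbut-2-en-1-yl)chroman-4-one | COCOc1ccc(cc1CC=C(C)C)[C@H]1Oc2c(CC=C(C)C)c(OCOC)cc(OCOC)c2C(=O)[C@@H]1O
F8 | step 6 | (S)-2-[3-(3-methylbut-2-en-1-yl)-4-(triisopropylsilyloxy)phenyl]-2,3-dihydro-4H-pyran-4-one | CC(C)=CCc1cc(ccc1O[Si](C(C)C)(C(C)C)C(C)C)[C@@H]1CC(=O)C=CO1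
F9 | step 6 | (2R,3R)-3-hydroxy-2-[3-(3-methylbut-2-en-1-yl)-4-(triisopropylsilyloxy)phenyl]-2,3-dihydro-4H-pyran-4-one | CC(C)=CCc1cc(ccc1O[Si](C(C)C)(C(C)C)C(C)C)[C@H]1OC=CC(=O)[C@@H]1O
F10 | step 6 | (2R,3R)-3-(tert-butyldimethylsilyloxy)-2-[3-(3-methylbut-2-en-1-yl)-4-(triisopropylsilyloxy)phenyl]-2,3-dihydro-4H-pyran-4-one | CC(C)=CCc1cc(ccc1O[Si](C(C)C)(C(C)C)C(C)C)[C@H]1OC=CC(=O)[C@@H]1O[Si](C)(C)C(C)(C)C
F11 | step 7 | (2R,3S)-5-bromo-3-hydroxy-2-[3-(3-methylbut-2-en-1-yl)-4-(triisopropylsilyloxy)phenyl]-2,3-dihydro-4H-pyran-4-one | CC(C)=CCc1cc(ccc1O[Si](C(C)C)(C(C)C)C(C)C)[C@H]1OC=C(Br)C(=O)[C@H]1O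
F12 | step 7 | (2R,3R)-5-bromo-2-[3-(3-methylbut-2-en-1-yl)-4-(triisopropylsilyloxy)phenyl]-4-oxo-3,4-dihydro-2H-pyran-3-yl 4-nitrobenzoate | CC(C)=CCc1cc(ccc1O[Si](C(C)C)(C(C)C)C(C)C)[C@H]1OC=C(Br)C(=O)[C@@H]1OC(=O)c1ccc(cc1)[N+](=O)[O-]
F13 | step 7 | (2R,3R)-5-bromo-3-hydroxy-2-[3-(3-methylbut-2-en-1-yl)-4-(triisopropylsilyloxy)phenyl]-2,3-dihydro-4H-pyran-4-one | CC(C)=CCc1cc(ccc1O[Si](C(C)C)(C(C)C)C(C)C)[C@H]1OC=C(Br)C(=O)[C@@H]1O
F14 | step 4 | (E)-4-methoxy-2-oxobut-3-en-1-yl acetate | CO/C=C/C(=O)COC(C)=O
F15 | step 4 | (E)-1-hydroxy-4-methoxybut-3-en-2-one | CO/C=C/C(=O)CO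
A1 | alternative 1 | (2R,3R)-7-(tert-butyldimethylsilyloxy)-3-hydroxy-2-[4-(2-methylbut-3-en-2-yloxy)phenyl]-5-(3-methylbut-2-en-1-yloxy)chroman-4-one | C=CC(C)(C)Oc1ccc(cc1)[C@H]1Oc2cc(O[Si](C)(C)C(C)(C)C)cc(OCC=C(C)C)c2C(=O)[C@@H]1O
A2 | alternative 1 | 7-O-(tert-butyldimethylsilyl)-lespedezaflavanone C | CC(C)=CCc1cc(ccc1O)[C@H]1Oc2c(CC=C(C)C)c(O[Si](C)(C)C(C)(C)C)cc(O)c2C(=O)[C@@H]1O
A3 | alternative 2 | racemic 2-{1-[4-(methoxymethoxy)-3-(3-methylbut-2-en-1-yl)phenyl]-2-oxoethoxy}-4,6-bis(methoxymethoxy)-3-(3-methylbut-2-en-1-yl)benzaldehyde | COCOc1ccc(cc1CC=C(C)C)C(C=O)Oc1c(CC=C(C)C)c(OCOC)cc(OCOC)c1C=O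
A4 | alternative 2 | 5,7,4'-tris-O-(methoxymethyl)-lespedezaflavanone C | COCOc1ccc(cc1CC=C(C)C)[C@H]1Oc2c(CC=C(C)C)c(OCOC)cc(OCOC)c2C(=O)[C@@H]1O
A5 | alternative 3 | (2R,3R)-3-[2-bromo-3,5-bis(methoxymethoxy)-6-(3-methylbut-2-en-1-yl)phenoxy]-2-(tert-butyldimethylsilyloxy)-N-methoxy-3-[4-(methoxymethoxy)-3-(3-methylbut-2-en-1-yl)phenyl]-N-methylpropanamide | COCOc1ccc(cc1CC=C(C)C)[C@@H](Oc1c(CC=C(C)C)c(OCOC)cc(OCOC)c1Br)[C@@H](O[Si](C)(C)C(C)(C)C)C(=O)N(C)OC
A6 | alternative 3 | 3-O-(tert-butyldimethylsilyl)-5,7,4'-tris-O-(methoxymethyl)-lespedezaflavanone C | COCOc1ccc(cc1CC=C(C)C)[C@H]1Oc2c(CC=C(C)C)c(OCOC)cc(OCOC)c2C(=O)[C@@H]1O[Si](C)(C)C(C)(C)C
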